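All constants are assumed; the flask was simulated.

On a plate it is tempting to spend the wells on the free base, and that was the pitfall I watched for in this flask.

the same everywhere: electrophile 20 mM; nucleophile 19.0 mM; protic impurity 6.00 mM; scavenger 20.0 mM; time 80 min
- teal: free base 40.0 mM
- red: free base 90.0 mM
- ochre: free base 60.0 mM

    acid set free + scavenger → scavenged by-product (k1 = 59.8 /M/s)
    nucleophile + acid set free ⇌ idle adduct, settled at all times (K2 = 36 /M)
    nucleophile + protic impurity → quenched reagent (k3 = 1.93 /M/s)
    acid set free + free base ⇌ salt of the base (K4 = 362 /M, k4 = 21.8 /M/s)
    electrophile + nucleophile → acid set free + product (k5 = 59.7 /M/s)
    nucleophile + acid set free ⇌ protonated nucleophile, settled at all times (K6 = 46000 /M)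

- part of the electrophile that has reacted at the end, teal
- part of the electrophile that has reacted at the end, red
- part of the electrophile that has reacted at the end, ochre
- what raising the concentration of free base from its lowest to its highest value here does to the part of the electrophile that has reacted (changes below 5 percentage points count as none) (no change / it rises / it falls)

- acid set free is meant together with its idle adduct
- run time (teal): 80 min

Two numbers seemed not to go together. My zero of the scale was the one-for-one case: the nucleophile, the limiting reagent since its 19.0 mM is less than the 20 mM of electrophile, turns wholly into product, which gives 95.0%. Yet each product frees one acid, and in teal at the start the equilibrium constant times charge is 870 for the nucleophile against 14 for the free base, so at the start the acid sits on the nucleophile rather than on the base.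

The binding is a balance, though, and the scavenger, charged at 20.0 mM against 19.0 mM of nucleophile, takes acid for good. With those bindings and the scavenger held at their starting strength, I reckoned a half-life of the bound acid of 8.59 min in teal and 8.77 min in red. Both are shorter than the 80 min run, so I took the base as changing the pace and expected the parked nucleophile back.

That left the impurity. The two steps that use nucleophile up for good are both first order in it, so parking does not alter their split. I called the selectivity factor S the rate constant with electrophile over the rate constant with impurity, 30.9. The fraction of impurity left is then the fraction of electrophile left, raised to the power one over S. Starting from the zero of the scale, I reckoned for teal a loss of 0.554 mM of nucleophile to impurity. A second pass gives 0.476 mM, so my figure for teal is 92.6%, which is 2.4 percentage points below the zero.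

The forecast gave 92.6% for teal, 92.6% for red and 92.6% for ochre, with no change, holding that “the amount of base changes the pace but not the endpoint”.

The simulation gave 92.6% for teal, 92.6% for red and 92.6% for ochre, a change of 0 points, so the trend is no change. With the quench struck out, teal gave 95.0%. S prices that distance at 0.476 mM of nucleophile, and teal held 0.484 mM of quenched reagent after 80.0 min.

Take teal with 4.8 mM of nucleophile: S gives a loss of 0.0530 mM and so 23.7%. The simulation gave 23.7% for that flask, with 0.0523 mM of quenched reagent.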